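**Retrosynthetic overview**

1. The 2H-chromene comes from a (2R)-chroman-4-one by C4 reduction and dehydration; the chromanone comes from a 2-alkyl-5-hydroxychromone by Cu-catalysed enantioselective 1,4-methylation, which sets chromene C2.
2. The chromone (pyranone ring, closed last) comes from Claisen condensation and cyclodehydration of mirror-symmetric 2,6-dihydroxy-3,4,5-trimethoxyacetophenone with a cyclohexenylpropanoate ester; the symmetry of the arene fixes the regiochemistry.
3. The ester comes from a ring ketone by kinetic enol triflate formation and Negishi methylation (ring C3 methyl and the C3=C4 alkene), after regiospecific α-methylation at ring C2.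
4. Key C–C bond: ring quaternary carbon to side-chain CH2, made by catalytic enantioselective conjugate addition of a zinc ester homoenolate (β-carbanion of ethyl propanoate, from a siloxycyclopropane) to 3-methylcyclohex-2-en-1-one; two carbons that are each β to a carbonyl are joined.
5. Ring order: the carbocycle is bought and decorated first, the arene is elaborated from 1,2,3-trimethoxybenzene, and the pyran ring is formed last.

Assumption: the descriptors read from the SMILES are 2R for the chromene carbon and 1S,2S for the cyclohexene (ring methyls cis, side chain trans to the C2 methyl). Cyclohexene numbering below: C1 quaternary, C2 CHMe, C3 =CMe.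

**Step 1**
Reactants: 1 3-methylcyclohex-2-en-1-one; 2 (1-ethoxycyclopropoxy)trimethylsilane
Product: 4 ethyl 3-[(1S)-1-methyl-3-(trimethylsilyloxy)cyclohex-2-en-1-yl]propanoate, via bis(3-ethoxy-3-oxopropyl)zinc 3 (not isolated)
Conditions: 2 (2.4 equiv), ZnCl2 (1.2 equiv), Et2O, rt, 1 h; then 1, (CuOTf)2·C6H6 (3 mol %), chiral C2-symmetric imidazolinium salt (NHC precursor, 7 mol %) and KN(SiMe3)2 (7 mol %), Et2O–THF, −30 → 0 °C; Et3N, pentane, cold aq NaHCO3
Reagents that add atoms: chlorotrimethylsilane (generated in the flask from 2 and ZnCl2), C[Si](C)(C)Cl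
Why: Proposed new method: the dialkylzinc-type homoenolate 3 (ring-opened siloxycyclopropane, a β-acyl carbanion) transfers its alkyl group to a chiral NHC–copper centre, which adds it to the Re face of C3 of enone 1 in a copper-catalysed asymmetric conjugate addition, creating the quaternary (S) centre while the chlorotrimethylsilane made in the flask silylates the enolate and releases the catalyst; the closest known reactions are the copper-catalysed, chlorosilane-accelerated conjugate addition of this zinc homoenolate to β,β-disubstituted enones (racemic) and the NHC–copper-catalysed asymmetric conjugate addition of dialkylzincs to 3-methylcyclohexenone.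

**Step 2**
Reactants: 4 ethyl 3-[(1S)-1-methyl-3-(trimethylsilyloxy)cyclohex-2-en-1-yl]propanoate
Product: 5 ethyl 3-[(1S,2S)-1,2-dimethyl-3-oxocyclohexyl]propanoate
Conditions: BnMe3N+ F− (dried, 1.1 equiv), MeI (5 equiv), 4 Å MS, THF, −20 °C → rt; chromatography to remove the minor C2 epimer
Reagents that add atoms: iodomethane, CI
Why: Regiospecific fluoride-mediated enolate alkylation of a silyl enol ether (quaternary ammonium enolate method): MeI attacks C2 of the half-chair enolate axially, anti to the larger pseudoaxial propanoate chain on the neighbouring quaternary carbon, so the new methyl ends up trans to the chain and cis to the ring methyl (expected d.r. about 4:1).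

**Step 3**
Reactants: 5 ethyl 3-[(1S,2S)-1,2-dimethyl-3-oxocyclohexyl]propanoate
Product: 6 (5S,6S)-5-(3-ethoxy-3-oxopropyl)-5,6-dimethylcyclohex-1-en-1-yl trifluoromethanesulfonate
Conditions: KN(SiMe3)2 (1.05 equiv), THF, −78 °C; PhNTf2 (1.1 equiv), −78 → 0 °C
Reagents that add atoms: N-phenylbis(trifluoromethanesulfonimide), O=S(=O)(N(c1ccccc1)S(=O)(=O)C(F)(F)F)C(F)(F)F
Why: Kinetic enolate formation and O-triflation: the ketone is more acidic than the ester and the base removes a proton from the unhindered ring CH2 rather than the methine flanked by the quaternary carbon, so the C2 stereocentre is untouched.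

**Step 4**
Reactants: 6 (5S,6S)-5-(3-ethoxy-3-oxopropyl)-5,6-dimethylcyclohex-1-en-1-yl trifluoromethanesulfonate
Product: 7 ethyl 3-[(1S,2S)-1,2,3-trimethylcyclohex-3-en-1-yl]propanoate
Conditions: MeZnCl (2 equiv), Pd(PPh3)4 (5 mol %), THF, 50 °C
Reagents that add atoms: methylzinc chloride, C[Zn]Cl
Why: Negishi cross-coupling of an enol triflate installs the vinylic methyl with the double bond fixed at C3=C4; the ester and both stereocentres are inert to the organozinc.

**Step 5**
Reactants: 8 1,2,3-trimethoxybenzene
Product: 9 1,5-dibromo-2,3,4-trimethoxybenzene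
Conditions: NBS (2.1 equiv), MeCN, 0 °C → rt
Reagents that add atoms: N-bromosuccinimide, O=C1CCC(=O)N1Br
Why: Electrophilic aromatic bromination occurs twice at the positions para to the two outer methoxy groups (the central methoxy is twisted out of conjugation), giving the symmetric 4,6-dibromide.

**Step 6**
Reactants: 9 1,5-dibromo-2,3,4-trimethoxybenzene
Product: 10 4,5,6-trimethoxybenzene-1,3-diol
Conditions: Pd2(dba)3 (2 mol %), t-BuXPhos (8 mol %), KOH (6 equiv), 1,4-dioxane–H2O (1:1), degassed, 100 °C; then 1 M HCl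
Reagents that add atoms: potassium hydroxide, [K+].[OH-]
Why: Palladium-catalysed hydroxylation of aryl bromides (C–O cross-coupling with hydroxide) with a bulky biarylphosphine converts both C–Br bonds to phenols and suppresses diaryl ether formation.

**Step 7**
Reactants: 10 4,5,6-trimethoxybenzene-1,3-diol
Product: 11 1-(2,6-dihydroxy-3,4,5-trimethoxyphenyl)ethan-1-one
Conditions: AcOH, BF3·OEt2 (3 equiv), 80 °C; aq NaOAc
Reagents that add atoms: acetic acid, CC(=O)O
Why: Friedel–Crafts acylation (through O-acetylation and Fries rearrangement) can only occur at the single free ring carbon between the two hydroxyls, giving the symmetric acetophenone.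

**Step 8**
Reactants: 7 ethyl 3-[(1S,2S)-1,2,3-trimethylcyclohex-3-en-1-yl]propanoate; 11 1-(2,6-dihydroxy-3,4,5-trimethoxyphenyl)ethan-1-one
Product: 13 5-hydroxy-6,7,8-trimethoxy-2-{2-[(1S,2S)-1,2,3-trimethylcyclohex-3-en-1-yl]ethyl}-4H-chromen-4-one, via 1,3-diketone 12 (not isolated)
Conditions: 11, LiN(SiMe3)2 (4.2 equiv), THF, −78 → −10 °C; 7 (1.1 equiv), −78 °C → rt; 1 M HCl; then AcOH, HCl (cat.), 50 °C
Reagents that add atoms: none
Why: Claisen condensation of the acetophenone trianion with the ester followed by acid cyclodehydration is the standard route to 2-(2-substituted-ethyl)chromones; because 11 is symmetric either phenol gives the same chromone and the other remains as the 5-OH.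

**Step 9**
Reactants: 13 5-hydroxy-6,7,8-trimethoxy-2-{2-[(1S,2S)-1,2,3-trimethylcyclohex-3-en-1-yl]ethyl}-4H-chromen-4-one
Product: 14 (2R)-5-hydroxy-6,7,8-trimethoxy-2-methyl-2-{2-[(1S,2S)-1,2,3-trimethylcyclohex-3-en-1-yl]ethyl}-2,3-dihydro-4H-chromen-4-one
Conditions: AlMe3 (4 equiv; the first equivalent converts the 5-OH to its aluminium phenoxide), Cu(O2CC4H3S) (copper thiophene-2-carboxylate, 5 mol %), TADDOL-derived chiral phosphine–phosphite ligand (6 mol %), Et2O, −30 → 0 °C; 1 M HCl, 0 °C
Reagents that add atoms: trimethylaluminium, C[Al](C)C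
Why: Copper-catalysed asymmetric 1,4-addition of AlMe3 to a 2-alkylchromenone (the reaction type used to build the quaternary chromane centre of tocopherol) delivers methyl to the Si face of C2 under ligand control, setting the (R) centre independently of the remote ring stereocentres.

**Step 10**
Reactants: 14 (2R)-5-hydroxy-6,7,8-trimethoxy-2-methyl-2-{2-[(1S,2S)-1,2,3-trimethylcyclohex-3-en-1-yl]ethyl}-2,3-dihydro-4H-chromen-4-one
Product: 16 (2R)-6,7,8-trimethoxy-2-methyl-2-{2-[(1S,2S)-1,2,3-trimethylcyclohex-3-en-1-yl]ethyl}-2H-chromen-5-ol, via chroman-4-ol 15 (not isolated)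
Conditions: NaBH4 (3 equiv), MeOH–THF, 0 °C → rt; aq NH4Cl; then PPTS (10 mol %), toluene, 60 °C
Reagents that add atoms: none
Why: Hydride reduction of the aryl ketone followed by mild acid-catalysed dehydration of the very electron-rich benzylic alcohol (through the stabilised benzylic cation or o-quinone methide) gives the C3=C4 alkene without touching the C2–O bond, so the (R) centre is kept.

**Compound list**

1 | 3-methylcyclohex-2-en-1-one | CC1=CC(=O)CCC1 | starting material
2 | (1-ethoxycyclopropoxy)trimethylsilane | CCOC1(O[Si](C)(C)C)CC1 | starting material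
3 | bis(3-ethoxy-3-oxopropyl)zinc | CCOC(=O)CC[Zn]CCC(=O)OCC | intermediate
4 | ethyl 3-[(1S)-1-methyl-3-(trimethylsilyloxy)cyclohex-2-en-1-yl]propanoate | CCOC(=O)CC[C@]1(C)CCCC(O[Si](C)(C)C)=C1 | intermediate
5 | ethyl 3-[(1S,2S)-1,2-dimethyl-3-oxocyclohexyl]propanoate | CCOC(=O)CC[C@]1(C)CCCC(=O)[C@H]1C | intermediate
6 | (5S,6S)-5-(3-ethoxy-3-oxopropyl)-5,6-dimethylcyclohex-1-en-1-yl trifluoromethanesulfonate | CCOC(=O)CC[C@]1(C)CCC=C(OS(=O)(=O)C(F)(F)F)[C@H]1C | intermediate
7 | ethyl 3-[(1S,2S)-1,2,3-trimethylcyclohex-3-en-1-yl]propanoate | CCOC(=O)CC[C@]1(C)CCC=C(C)[C@H]1C | intermediate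
8 | 1,2,3-trimethoxybenzene | COc1cccc(OC)c1OC | starting material
9 | 1,5-dibromo-2,3,4-trimethoxybenzene | COc1c(Br)cc(Br)c(OC)c1OC | intermediate
10 | 4,5,6-trimethoxybenzene-1,3-diol | COc1c(O)cc(O)c(OC)c1OC | intermediate
11 | 1-(2,6-dihydroxy-3,4,5-trimethoxyphenyl)ethan-1-one | COc1c(O)c(C(C)=O)c(O)c(OC)c1OC | intermediate
12 | 1-(2,6-dihydroxy-3,4,5-trimethoxyphenyl)-5-[(1S,2S)-1,2,3-trimethylcyclohex-3-en-1-yl]pentane-1,3-dione | COc1c(O)c(C(=O)CC(=O)CC[C@]2(C)CCC=C(C)[C@H]2C)c(O)c(OC)c1OC | intermediate
13 | 5-hydroxy-6,7,8-trimethoxy-2-{2-[(1S,2S)-1,2,3-trimethylcyclohex-3-en-1-yl]ethyl}-4H-chromen-4-one | COc1c(O)c2c(c(OC)c1OC)OC(CC[C@]1(C)CCC=C(C)[C@H]1C)=CC2=O | intermediate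
14 | (2R)-5-hydroxy-6,7,8-trimethoxy-2-methyl-2-{2-[(1S,2S)-1,2,3-trimethylcyclohex-3-en-1-yl]ethyl}-2,3-dihydro-4H-chromen-4-one | COc1c(O)c2c(c(OC)c1OC)O[C@](C)(CC[C@]1(C)CCC=C(C)[C@H]1C)CC2=O | intermediate
15 | (2R)-6,7,8-trimethoxy-2-methyl-2-{2-[(1S,2S)-1,2,3-trimethylcyclohex-3-en-1-yl]ethyl}-3,4-dihydro-2H-chromene-4,5-diol (both C4 epimers) | COc1c(O)c2c(c(OC)c1OC)O[C@](C)(CC[C@]1(C)CCC=C(C)[C@H]1C)CC2O | intermediate
16 | (2R)-6,7,8-trimethoxy-2-methyl-2-{2-[(1S,2S)-1,2,3-trimethylcyclohex-3-en-1-yl]ethyl}-2H-chromen-5-ol | COc1c(O)c2c(c(OC)c1OC)O[C@](C)(CC[C@]1(C)CCC=C(C)[C@H]1C)C=C2 | target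

**Totals**

Total step count: 10. Longest linear sequence: 7 steps (steps 1, 2, 3, 4, 8, 9, 10); the arene branch is 3 steps (5–7).

**Steps most likely to fail, with fallbacks**

Step 1. The combination is untested: the internally chelated homoenolate may transfer slowly to the chiral copper catalyst, and the chlorosilane may disturb the ligand, so both conversion and ee are uncertain. The fallback sets out from zinc homoenolate 3 and comes back at 4. Compound 3 is coupled under Pd(PPh3)4 catalysis in THF with 3-bromocyclohex-2-en-1-one F1. This is a formal addition–elimination at the enone β-carbon and keeps the same polarity-reversed bond. It gives ethyl 3-(3-oxocyclohex-1-en-1-yl)propanoate F2. The quaternary centre is then set by the well-precedented Cu(O2CC4H3S)/phosphoramidite-catalysed conjugate addition of AlMe3 (Et2O, −30 °C), and the aluminium enolate is silylated in the flask with TMSOTf to give 4.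

Step 2. The face selectivity rests only on methyl versus CH2CH2CO2Et at the neighbouring quaternary carbon, so the d.r. may be low. The reactive ammonium enolate could also close onto the ester (Dieckmann). The fallback sets out from 4 and comes back at 5, and replaces substrate-controlled alkylation by catalyst-controlled hydrogenation. Compound 4 is treated with Eschenmoser's salt (CH2=NMe2+ I−, CH2Cl2) to give the Mannich base ethyl 3-[(1S)-2-[(dimethylamino)methyl]-1-methyl-3-oxocyclohexyl]propanoate F3. Quaternisation with MeI and elimination with NaHCO3 give the α-methylene ketone ethyl 3-[(1S)-1-methyl-2-methylidene-3-oxocyclohexyl]propanoate F4. Hydrogenation with Ru(OAc)2(BINAP) (the BINAP enantiomer that adds H2 to the face cis to the propanoate chain; H2, MeOH) then gives 5 under neutral conditions.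

Step 9. The free 5-OH becomes an aluminium phenoxide chelated to the C4 carbonyl, which may slow the addition or erode the ee on a tetrasubstituted vinylogous-ester acceptor. The fallback sets out from 13 and comes back at 14, and takes the phenol out of the stereo-determining step. Compound 13 is O-methylated (MeI, K2CO3, acetone) to 5,6,7,8-tetramethoxy-2-{2-[(1S,2S)-1,2,3-trimethylcyclohex-3-en-1-yl]ethyl}-4H-chromen-4-one F5, the fully O-alkylated substrate class for which the addition is established. The same Cu/AlMe3 addition gives (2R)-5,6,7,8-tetramethoxy-2-methyl-2-{2-[(1S,2S)-1,2,3-trimethylcyclohex-3-en-1-yl]ethyl}-2,3-dihydro-4H-chromen-4-one F6. BCl3 (CH2Cl2, −78 °C) then cleaves only the methyl ether peri to the carbonyl (chelation-directed) to give 14.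

**Further compounds**

F1 | step 1 | 3-bromocyclohex-2-en-1-one | BrC1=CC(=O)CCC1
F2 | step 1 | ethyl 3-(3-oxocyclohex-1-en-1-yl)propanoate | CCOC(=O)CCC1=CC(=O)CCC1
F3 | step 2 | ethyl 3-[(1S)-2-[(dimethylamino)methyl]-1-methyl-3-oxocyclohexyl]propanoate (C2 epimers) | CCOC(=O)CC[C@]1(C)CCCC(=O)C1CN(C)C
F4 | step 2 | ethyl 3-[(1S)-1-methyl-2-methylidene-3-oxocyclohexyl]propanoate | CCOC(=O)CC[C@]1(C)CCCC(=O)C1=C
F5 | step 9 | 5,6,7,8-tetramethoxy-2-{2-[(1S,2S)-1,2,3-trimethylcyclohex-3-en-1-yl]ethyl}-4H-chromen-4-one | COc1c(OC)c2c(c(OC)c1OC)OC(CC[C@]1(C)CCC=C(C)[C@H]1C)=CC2=O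
F6 | step 9 | (2R)-5,6,7,8-tetramethoxy-2-methyl-2-{2-[(1S,2S)-1,2,3-trimethylcyclohex-3-en-1-yl]ethyl}-2,3-dihydro-4H-chromen-4-one | COc1c(OC)c2c(c(OC)c1OC)O[C@](C)(CC[C@]1(C)CCC=C(C)[C@H]1C)CC2=O
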